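In lifetimes of the electrophile, not in minutes, we count how far this flask gets.

electrophile 0.050 M (fed, over 2.0 min); solid nucleophile 0.150 M; gas 2.9 mM (held); time 50 min

    electrophile + nucleophile → acid set free + product (k1 = 0.052 L mol⁻¹ s⁻¹)
    nucleophile + acid set free ⇌ protonated nucleophile, settled at all times (K2 = 1.2 × 10⁵ L mol⁻¹)
    acid set free + free base ⇌ salt of the base, settled at all times (K3 = 3500 L mol⁻¹)
    solid nucleophile ⇌ nucleophile, rate k4*(cs4 - [nucleophile]) while solid is left; crystals form when [nucleophile] > cs4 (cs4 = 17 mM, k4 = 0.019 s⁻¹)
    2 free base → homo dimer (k5 = 2.4 L mol⁻¹ s⁻¹)
    gas ⇌ free base, rate k6*(csat - [free base]) (k6 = 0.020 s⁻¹, csat = 2.9 mM)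

1. part of the electrophile that has reacted at 50 min
2. share of free nucleophile in free nucleophile and protonated nucleophile together, at 50 min

- a doubled species enters its step squared and goes two at a time
- solid, in amounts per volume of the solution: solid nucleophile
- at the start none of free base is dissolved
- at the start none of the solid nucleophile is in solution
- run time (flask): 50 min

Dissolution has the rate constant 0.019 s⁻¹, against 8.84 × 10⁻⁴ s⁻¹ for step 1 with [nucleophile] at its solubility. So in this flask we treat step 1 as pseudo-first-order at that rate. Over the whole time this gives 2.65 lifetimes. The feed brings the electrophile in on average at 1.00 min, which trims the count by a factor 0.980 to 2.60 turnovers, the lifetimes at full rate that fit into the run. In this count the electrophile left is the exponential of minus the turnovers, here 7.43%, so the count gives 92.6% reacted.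

But each turn frees acid, and the acid goes to a second nucleophile, since K2·cs4 exceeds K3·csat. Dissolution must therefore deliver two nucleophile per turn. Let the sag be 0.274; at the full charge this demand lowers the rate by a factor 1.27, and the sag fades as the electrophile goes. Summed over the run, we reckon the turnovers lost as the sag times the part reacted.

| Count | Turnovers |
|---|---|
| Full rate, feed allowed for | 2.60 |
| Lost to the sag | 0.254 |
| Left | 2.35 |

So we expect 90.4% reacted. The solid must supply 0.107 M, with the dissolved level counted, which is less than its 0.150 M.

The forecast gave 90% (87% to 92%) and 27% (25% to 29%), holding that “Solid nucleophile outlasts the run”.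

The flask gives 90.3% reacted and a free share of 26.9%. In the neighbouring flask with 0.12 M of electrophile the turnovers stay at 2.60, but the sag grows to 0.657, which leaves 1.99 turnovers and 86.3% reacted. That asks for 0.224 M of nucleophile, more than the 0.150 M of solid. At two per turn, the solid in that neighbouring flask covers 62.5% of the electrophile. That neighbouring flask reaches 64.8%, with solid nucleophile at 0% and salt of the base at 0.00545 M.

(Its constants were set for the occasion; the flask was simulated.)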